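The target is a meso 1,4-diketone: C2 and C3 of the butane-1,4-dione chain each bear one 2,4-dihydroxybenzoyl group (ring A) and one CH2 arm leading to a 4-hydroxyphenyl ring (ring B). This C2–C3 pair maps onto a cis-4,5-diaroylcyclohexene whose ring carbons C3 and C6 are the two benzylic carbons. One thermal [4+2] cycloaddition of buta-1,3-diene to a (Z)-1,4-diarylbut-2-ene-1,4-dione forms both C–CH2 bonds, the cyclohexene ring and both stereocentres as a cis, hence meso, pair. The dienophile is the Z-enedione with two 2,4-bis(benzyloxy)phenyl ketones. The ring alkene is later cleaved to two carboxyl groups, each exchanged for a ring B aryl group by decarboxylative coupling.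

Key step: step 4

Assumption: all six phenols are carried as benzyl ethers, because a closing Lewis-acid dealkylation could epimerise or cyclodehydrate (to a furan) the 2,3-disubstituted 1,4-diketone whereas hydrogenolysis is neutral; this rules out an AlCl3 acylation, so the Z-enedione is made by oxidative opening of a 2,5-diarylfuran; 2,5-bis(tributylstannyl)furan and 4-(benzyloxy)phenylmagnesium bromide (THF solution) are taken as purchasable.

Step 1
Reactants: 1 4-bromobenzene-1,3-diol
Product: 2 1-bromo-2,4-bis(benzyloxy)benzene
Conditions: BnBr (2.3 equiv), K2CO3 (3 equiv), DMF, 60 °C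
Reagents that add atoms: benzyl bromide, BrCc1ccccc1
Why: Williamson ether synthesis, in which both phenoxides are alkylated by SN2 at the benzylic bromide; the benzyl ethers should survive every later step and leave at the end by neutral hydrogenolysis, and no stereocentre is formed.

Step 2
Reactants: 2 1-bromo-2,4-bis(benzyloxy)benzene (2.2 equiv); 3 2,5-bis(tributylstannyl)furan
Product: 4 2,5-bis[2,4-bis(benzyloxy)phenyl]furan
Conditions: Pd(PPh3)4 (5 mol%), toluene, 110 °C, argon
Reagents that add atoms: none
Why: Double Stille coupling, in which zerovalent palladium inserts into each aryl C–Br bond, the 2-furylstannane transmetalates readily and reductive elimination joins furan C2 and C5 to the two aryl rings; no stereocentre is formed.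

Step 3
Reactants: 4 2,5-bis[2,4-bis(benzyloxy)phenyl]furan
Product: 5 (Z)-1,4-bis[2,4-bis(benzyloxy)phenyl]but-2-ene-1,4-dione
Conditions: mCPBA (1.05 equiv), CH2Cl2, −20 to 0 °C, dark
Reagents that add atoms: 3-chloroperoxybenzoic acid, OOC(=O)c1cccc(Cl)c1
Why: Peracid oxidative ring opening of a 2,5-disubstituted furan, in which epoxidation of one ring C=C bond and collapse of the epoxide cleave the C2–O bond so that C2 and C5 become the two ketones and the former ring C3–C4 bond becomes the alkene, which is Z because the ring held it cis; low temperature and exclusion of light should keep it Z.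

Step 4
Reactants: 5 (Z)-1,4-bis[2,4-bis(benzyloxy)phenyl]but-2-ene-1,4-dione; 6 buta-1,3-diene
Product: 7 cis-4,5-bis[2,4-bis(benzyloxy)benzoyl]cyclohexene (4R,5S, meso)
Conditions: buta-1,3-diene in excess (condensed in at −78 °C), BHT (cat.), toluene, 100 °C, sealed tube, dark
Reagents that add atoms: none
Why: Thermal Diels–Alder reaction, in which the s-cis diene and the doubly acyl-activated alkene combine in a concerted suprafacial [4π+2π] cycloaddition; the closest known reaction type is the addition of 1,2-diaroylethylenes to simple 1,3-dienes. The cyclohexene ring closes by intermolecular [4+2] annulation, both new ring bonds (C3–C4 and C5–C6 of the cyclohexene) forming in the same step. The two new stereocentres C4 and C5 are controlled by the Z geometry of the dienophile, which is transferred suprafacially to a cis (4R,5S, meso) pair. Because buta-1,3-diene is symmetrical, no regiochemical or endo/exo question arises at these centres, so the only selectivity needed is stereospecificity. It is secured by acid-free and base-free conditions in the dark with a radical inhibitor and an excess of the diene, under which the Z-enedione should not isomerise and the cis adduct, whose stereocentres are alpha to ketones, should not epimerise.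

Step 5
Reactants: 7 cis-4,5-bis[2,4-bis(benzyloxy)benzoyl]cyclohexene
Product: 9 meso-(3R,4S)-3,4-bis[2,4-bis(benzyloxy)benzoyl]hexanedioic acid, via dialdehyde 8 (not isolated)
Conditions: O3, CH2Cl2/MeOH, −78 °C (Sudan Red 7B end point); Me2S, −78 °C to rt; then NaClO2, NaH2PO4, 2-methyl-2-butene, t-BuOH/THF/H2O, 0 °C to rt
Reagents that add atoms: ozone, [O-][O+]=O; sodium chlorite, [Na+].[O-]Cl=O
Why: Ozonolysis (Criegee mechanism, reductive work-up) followed by Pinnick oxidation, in which the ring alkene should react with ozone far faster than the acyl-deactivated aryl rings, the dye marks the end point, and the buffered chlorite oxidation with a hypochlorite scavenger converts the crude dialdehyde to the diacid without base, so the two stereocentres alpha to the ketones are retained.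

Step 6
Reactants: 9 meso-(3R,4S)-3,4-bis[2,4-bis(benzyloxy)benzoyl]hexanedioic acid
Product: 10 bis(1,3-dioxoisoindolin-2-yl) meso-(3R,4S)-3,4-bis[2,4-bis(benzyloxy)benzoyl]hexanedioate
Conditions: N-hydroxyphthalimide (2.4 equiv), N,N'-diisopropylcarbodiimide (2.4 equiv), DMAP (10 mol%), CH2Cl2, 0 °C to rt
Reagents that add atoms: N-hydroxyphthalimide, ON1C(=O)c2ccccc2C1=O
Why: Carbodiimide esterification of the Steglich type, in which the O-acylisourea of each primary carboxyl group is captured by N-hydroxyphthalimide under near-neutral conditions that leave the ketone alpha-stereocentres untouched.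

Step 7
Reactants: 11 4-(benzyloxy)phenylmagnesium bromide
Product: 12 [4-(benzyloxy)phenyl]zinc chloride (THF solution, used directly)
Conditions: ZnCl2 (1.1 equiv), LiCl, THF, 0 °C to rt
Reagents that add atoms: zinc chloride, [Zn+2].[Cl-].[Cl-]
Why: Transmetalation of an aryl Grignard reagent to zinc, giving an arylzinc chloride mild enough to tolerate the two ketones and the active esters of the coupling partner.

Step 8
Reactants: 10 bis(1,3-dioxoisoindolin-2-yl) meso-(3R,4S)-3,4-bis[2,4-bis(benzyloxy)benzoyl]hexanedioate; 12 [4-(benzyloxy)phenyl]zinc chloride (6 equiv)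
Product: 13 meso-(2R,3S)-2,3-bis[4-(benzyloxy)benzyl]-1,4-bis[2,4-bis(benzyloxy)phenyl]butane-1,4-dione
Conditions: NiCl2(MeOCH2CH2OMe) (40 mol%), 4,4'-di-tert-butyl-2,2'-bipyridine (80 mol%), THF/DMF, rt
Reagents that add atoms: none
Why: Nickel-catalysed decarboxylative Negishi-type arylation of redox-active esters, in which electron transfer from low-valent nickel fragments each ester to CO2, phthalimide anion and a primary alkyl radical that is captured at arylnickel and reductively eliminated to the benzylic C–aryl bond; the radical centres are the CH2 carbons, so the adjacent stereocentres are not touched.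

Step 9
Reactants: 13 meso-(2R,3S)-2,3-bis[4-(benzyloxy)benzyl]-1,4-bis[2,4-bis(benzyloxy)phenyl]butane-1,4-dione
Product: 14 meso-(2R,3S)-1,4-bis(2,4-dihydroxyphenyl)-2,3-bis(4-hydroxybenzyl)butane-1,4-dione (CNP0406969.1)
Conditions: H2 (1 atm), 10% Pd/C, THF/MeOH, rt
Reagents that add atoms: none
Why: Catalytic hydrogenolysis of benzyl aryl ethers, which cleaves all six O–CH2Ph bonds on palladium under neutral conditions and so avoids acid-promoted epimerisation or furan-forming cyclodehydration of the 1,4-diketone, while the electron-rich aryl ketones should not be reduced at ambient pressure.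

Compound list
1 | 4-bromobenzene-1,3-diol | Oc1ccc(Br)c(O)c1 | starting material
2 | 1-bromo-2,4-bis(benzyloxy)benzene | Brc1ccc(OCc2ccccc2)cc1OCc1ccccc1 | intermediate
3 | 2,5-bis(tributylstannyl)furan | CCCC[Sn](CCCC)(CCCC)c1ccc(o1)[Sn](CCCC)(CCCC)CCCC | starting material
4 | 2,5-bis[2,4-bis(benzyloxy)phenyl]furan | c1c(-c2ccc(OCc3ccccc3)cc2OCc2ccccc2)oc(-c2ccc(OCc3ccccc3)cc2OCc2ccccc2)c1 | intermediate
5 | (Z)-1,4-bis[2,4-bis(benzyloxy)phenyl]but-2-ene-1,4-dione | O=C(/C=C\C(=O)c1ccc(OCc2ccccc2)cc1OCc1ccccc1)c1ccc(OCc2ccccc2)cc1OCc1ccccc1 | intermediate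
6 | buta-1,3-diene | C=CC=C | starting material
7 | cis-4,5-bis[2,4-bis(benzyloxy)benzoyl]cyclohexene (4R,5S, meso) | O=C(c1ccc(OCc2ccccc2)cc1OCc1ccccc1)[C@@H]1CC=CC[C@@H]1C(=O)c1ccc(OCc2ccccc2)cc1OCc1ccccc1 | intermediate
8 | meso-(3R,4S)-3,4-bis[2,4-bis(benzyloxy)benzoyl]hexanedial | O=C(c1ccc(OCc2ccccc2)cc1OCc1ccccc1)[C@@H](CC=O)[C@@H](CC=O)C(=O)c1ccc(OCc2ccccc2)cc1OCc1ccccc1 | intermediate
9 | meso-(3R,4S)-3,4-bis[2,4-bis(benzyloxy)benzoyl]hexanedioic acid | O=C(c1ccc(OCc2ccccc2)cc1OCc1ccccc1)[C@@H](CC(=O)O)[C@@H](CC(=O)O)C(=O)c1ccc(OCc2ccccc2)cc1OCc1ccccc1 | intermediate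
10 | bis(1,3-dioxoisoindolin-2-yl) meso-(3R,4S)-3,4-bis[2,4-bis(benzyloxy)benzoyl]hexanedioate | O=C(c1ccc(OCc2ccccc2)cc1OCc1ccccc1)[C@@H](CC(=O)ON1C(=O)c2ccccc2C1=O)[C@@H](CC(=O)ON1C(=O)c2ccccc2C1=O)C(=O)c1ccc(OCc2ccccc2)cc1OCc1ccccc1 | intermediate
11 | 4-(benzyloxy)phenylmagnesium bromide | Br[Mg]c1ccc(OCc2ccccc2)cc1 | starting material
12 | [4-(benzyloxy)phenyl]zinc chloride | Cl[Zn]c1ccc(OCc2ccccc2)cc1 | intermediate
13 | meso-(2R,3S)-2,3-bis[4-(benzyloxy)benzyl]-1,4-bis[2,4-bis(benzyloxy)phenyl]butane-1,4-dione | O=C(c1ccc(OCc2ccccc2)cc1OCc1ccccc1)[C@@H](Cc1ccc(OCc2ccccc2)cc1)[C@@H](Cc1ccc(OCc2ccccc2)cc1)C(=O)c1ccc(OCc2ccccc2)cc1OCc1ccccc1 | intermediate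
14 | meso-(2R,3S)-1,4-bis(2,4-dihydroxyphenyl)-2,3-bis(4-hydroxybenzyl)butane-1,4-dione | O=C(c1ccc(O)cc1O)[C@@H](Cc1ccc(O)cc1)[C@@H](Cc1ccc(O)cc1)C(=O)c1ccc(O)cc1O | target

Total step count: 9. Longest linear sequence: 8 steps (steps 1 to 6, 8 and 9; step 7 is a one-step side branch).

Steps most likely to fail

Step 4 (key step). The cycloaddition of the twisted, electron-rich Z-dienophile may be slow, so that thermal or trace-catalysed Z-to-E isomerisation runs ahead of it and delivers the trans ring pair. The fallback sets the cis pair with a ring-locked dienophile and builds the aryl ketones afterwards; it sets out from diene 6 and bromide 2 and returns at 7. Buta-1,3-diene 6 is added to maleic anhydride (toluene, 60 °C) to give cis-cyclohex-4-ene-1,2-dicarboxylic anhydride F1, whose cis ring fusion cannot isomerise. Opening with N,O-dimethylhydroxylamine (CH2Cl2, rt) should give cis-6-[methoxy(methyl)carbamoyl]cyclohex-3-ene-1-carboxylic acid F2 as a racemate. Coupling of its free acid with the same amine (EDC·HCl, HOBt, N-methylmorpholine, CH2Cl2) should give the meso cis-N1,N2-dimethoxy-N1,N2-dimethylcyclohex-4-ene-1,2-dicarboxamide F3. Bromide 2 and magnesium in THF give [2,4-bis(benzyloxy)phenyl]magnesium bromide F4, which is added to F3 at −40 to 0 °C (Weinreb ketone synthesis). A cold NH4Cl quench of the chelated tetrahedral intermediates should release the cis diketone 7, where the route is rejoined.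

Step 8. The double coupling may stop short through reduction or homocoupling of the active ester, or through 1,2-acyl shift and β-hydride loss at the stage of the β-keto alkyl radical or alkylnickel species. The fallback is a cross-electrophile coupling without any arylmetal, starting from bis-ester 10. It is treated with 1-(benzyloxy)-4-iodobenzene, NiBr2(MeOCH2CH2OMe), 4,4'-di-tert-butyl-2,2'-bipyridine and zinc powder in DMA at rt. The arylnickel partner then forms from the aryl iodide in the flask, and the product should be 13 directly; no compound outside the list arises (F0).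

Step 5. Over-oxidation may occur, by ozone attack on the dialkoxyaryl rings or on the benzylic C–H bonds of the ethers, or the dialdehyde may undergo aldol self-condensation during handling. The fallback is an osmium and periodate cleavage starting from 7. Catalytic dihydroxylation (K2OsO2(OH)4, N-methylmorpholine N-oxide, acetone/H2O) should give cis-4,5-bis[2,4-bis(benzyloxy)benzoyl]cyclohexane-cis-1,2-diol F5, with the hydroxyls on the face opposite the aroyl groups. NaIO4 in buffered THF/H2O then cleaves the glycol to dialdehyde 8, which re-enters step 5 at the chlorite oxidation to 9.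

Further compounds
F1 | step 4 | cis-cyclohex-4-ene-1,2-dicarboxylic anhydride (3aR,7aS, meso) | O=C1OC(=O)[C@H]2CC=CC[C@@H]12
F2 | step 4 | cis-6-[methoxy(methyl)carbamoyl]cyclohex-3-ene-1-carboxylic acid (racemic, one enantiomer drawn) | CON(C)C(=O)[C@@H]1CC=CC[C@@H]1C(=O)O
F3 | step 4 | cis-N1,N2-dimethoxy-N1,N2-dimethylcyclohex-4-ene-1,2-dicarboxamide (1R,2S, meso) | CON(C)C(=O)[C@@H]1CC=CC[C@@H]1C(=O)N(C)OC
F4 | step 4 | [2,4-bis(benzyloxy)phenyl]magnesium bromide | Br[Mg]c1ccc(OCc2ccccc2)cc1OCc1ccccc1
F0 | step 8 | none | none
F5 | step 5 | cis-4,5-bis[2,4-bis(benzyloxy)benzoyl]cyclohexane-cis-1,2-diol (hydroxyls trans to the aroyl groups, meso) | O=C(c1ccc(OCc2ccccc2)cc1OCc1ccccc1)[C@@H]1C[C@@H](O)[C@@H](O)C[C@@H]1C(=O)c1ccc(OCc2ccccc2)cc1OCc1ccccc1
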